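The route rests on disconnecting the O1–C8a aryl ether bond of the 2H-pyran ring. C8a is the one oxygen-bearing carbon of the benzene ring that lies para, not ortho, to the C6 acyl carbon, so it can be traced to the bromine of symmetric 4-bromo-2,6-dimethoxybenzaldehyde, where the adjacent C4a position is iodinated without ambiguity. In a single operation a copper-catalysed intramolecular O-arylation lets the tertiary alkoxide of a Z-configured 3-hydroxy-3-methylbutenyl side chain replace that bromide, closing the pyran ring. The precursor is 4-bromo-3-[(1Z)-3-hydroxy-3-methylbut-1-enyl]-2,6-dimethoxybenzaldehyde. Aldol addition of acetophenone, oxidation and selective cleavage of the 5-methyl ether then complete the target.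

Key step: step 4

Remarks on the chemistry:
- In chromene numbering (O1, C2, C3, C4, C4a, C5 to C8, C8a) the target is 1-(5-hydroxy-7-methoxy-2,2-dimethyl-2H-chromen-6-yl)-3-phenylpropane-1,3-dione. The structures of the key-step precursor 5 and product 6 map onto it atom for atom and needed no correction.
- The target has no stereocentre. The only stereochemical element of the route is the Z alkene of 5, set in step 3.
- Compounds 1, 3 and 7 are assumed to be commercial.
- Species bound to a catalyst within a catalytic cycle are not numbered.
- The aldehyde of 5 is deliberately left unprotected, because it is the group that activates the bromide.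

Step 1
Reactants: 1 4-bromo-2,6-dimethoxybenzaldehyde
Product: 2 4-bromo-3-iodo-2,6-dimethoxybenzaldehyde
Conditions: NIS (1.1 equiv), TFA, MeCN, rt
Reagents that add atoms: N-iodosuccinimide, O=C1CCC(=O)N1I
Why: Electrophilic aromatic iodination (NIS activated by TFA) should occur at C3, which is ortho to one methoxy group, para to the other and equivalent to C5 by symmetry, so only one mono-iodide can form, and the deactivating iodine together with the limited reagent charge holds back a second substitution.

Step 2
Reactants: 2 4-bromo-3-iodo-2,6-dimethoxybenzaldehyde; 3 2-methylbut-3-yn-2-ol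
Product: 4 4-bromo-3-(3-hydroxy-3-methylbut-1-yn-1-yl)-2,6-dimethoxybenzaldehyde
Conditions: Pd(PPh3)2Cl2 (3 mol%), CuI (5 mol%), Et3N, THF, rt
Reagents that add atoms: none
Why: Sonogashira coupling, in which zerovalent palladium inserts into the C–I bond far faster than into the C–Br bond at room temperature, so the alkyne should be delivered to C3 only while the bromide, the aldehyde and the free tertiary alcohol are carried through.

Step 3
Reactants: 4 4-bromo-3-(3-hydroxy-3-methylbut-1-yn-1-yl)-2,6-dimethoxybenzaldehyde
Product: 5 4-bromo-3-[(1Z)-3-hydroxy-3-methylbut-1-en-1-yl]-2,6-dimethoxybenzaldehyde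
Conditions: H2 (1 atm), Pd/CaCO3 poisoned with Pb(OAc)2 (Lindlar catalyst), quinoline, EtOAc, rt
Reagents that add atoms: none
Why: Lindlar semi-hydrogenation, in which syn addition of one equivalent of hydrogen on the lead-poisoned palladium surface should give the Z alkene, while the poisoned catalyst and quinoline leave the aryl bromide, the aldehyde and the product alkene untouched if uptake is stopped at one equivalent.

Step 4
Reactants: 5 4-bromo-3-[(1Z)-3-hydroxy-3-methylbut-1-en-1-yl]-2,6-dimethoxybenzaldehyde
Product: 6 5,7-dimethoxy-2,2-dimethyl-2H-chromene-6-carbaldehyde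
Conditions: CuI (10 mol%), 3,4,7,8-tetramethyl-1,10-phenanthroline (20 mol%), Cs2CO3 (2 equiv), toluene, 100 °C, argon
Reagents that add atoms: none
Why: Carbonate deprotonates the tertiary alcohol and the alkoxide binds monovalent copper, which then activates the C4–Br bond of the benzaldehyde (the future C8a) and releases the O1–C8a bond by reductive elimination, while a direct addition–elimination through an adduct whose negative charge is delocalised into the para formyl group can operate alongside. The closest known reaction type is the Ullmann-type copper-catalysed intramolecular etherification of aryl bromides with alcohols, which is established for tertiary alcohols when a five- or six-membered ring is formed. The 2H-pyran ring closes in a 6-exo-trig mode, the alkoxide oxygen attacking the arene carbon whose C–Br bond lies outside the new ring. No stereocentre is created, and the Z alkene is carried into the ring as C3=C4. The step needs chemoselectivity for the bromide over the C2 methoxy group, which is also within reach of the alkoxide and ortho to the formyl group; bromide is the only site open to copper insertion and by far the better leaving group, and the cis alkene from step 3 holds the oxygen directly over it. The formyl group stays unprotected because it is the activating group and, being non-enolisable, should tolerate carbonate at this temperature.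

Step 5
Reactants: 6 5,7-dimethoxy-2,2-dimethyl-2H-chromene-6-carbaldehyde; 7 acetophenone
Product: 10 3-(5,7-dimethoxy-2,2-dimethyl-2H-chromen-6-yl)-3-hydroxy-1-phenylpropan-1-one (racemic), via lithium enolate of acetophenone 8 (not isolated), via lithium aldolate 9 (not isolated)
Conditions: 7, LDA, THF, −78 °C; then 6, −78 °C; AcOH, −78 °C
Reagents that add atoms: none
Why: Directed aldol addition, in which the preformed lithium enolate 8 adds to the non-enolisable aldehyde 6 through a lithium-chelated six-membered transition state at −78 °C, the cold acetic acid quench of aldolate 9 guards against retro-aldol cleavage and dehydration, and the new carbinol centre forms as a racemate that is erased by the oxidation in step 6.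

Step 6
Reactants: 10 3-(5,7-dimethoxy-2,2-dimethyl-2H-chromen-6-yl)-3-hydroxy-1-phenylpropan-1-one
Product: 11 1-(5,7-dimethoxy-2,2-dimethyl-2H-chromen-6-yl)-3-phenylpropane-1,3-dione
Conditions: IBX (2 equiv), EtOAc, 75 °C
Reagents that add atoms: none
Why: Oxidation of a β-hydroxy ketone to a 1,3-diketone with the pentavalent iodine reagent IBX, which under neutral conditions should oxidise the secondary benzylic alcohol without dehydration to the chalcone and without attack on the chromene alkene or the enolisable diketone product.

Step 7
Reactants: 11 1-(5,7-dimethoxy-2,2-dimethyl-2H-chromen-6-yl)-3-phenylpropane-1,3-dione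
Product: 13 1-(5-hydroxy-7-methoxy-2,2-dimethyl-2H-chromen-6-yl)-3-phenylpropane-1,3-dione, via aryloxydichloroborane chelate 12 (not isolated)
Conditions: BCl3 (3 equiv), CH2Cl2, −78 → 0 °C; then H2O, 0 °C → rt
Reagents that add atoms: none
Why: Chelation-directed Lewis-acid ether cleavage, in which BCl3 binds the C6 carbonyl oxygen and an ortho methoxy oxygen, and of the two ortho methoxy groups the C5 one, wedged between C4a and C6 and twisted out of the ring plane, is the more basic and the more strained, so chloride should remove its methyl group to give the six-membered boron chelate 12, which water hydrolyses to the hydrogen-bonded phenol; an excess of BCl3 is used because the enolised diketone takes up one equivalent as a boron diketonate that is hydrolysed in the same work-up.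

Compound list
1 | 4-bromo-2,6-dimethoxybenzaldehyde | COc1cc(Br)cc(OC)c1C=O | starting material
2 | 4-bromo-3-iodo-2,6-dimethoxybenzaldehyde | COc1cc(Br)c(I)c(OC)c1C=O | intermediate
3 | 2-methylbut-3-yn-2-ol | CC(C)(O)C#C | starting material
4 | 4-bromo-3-(3-hydroxy-3-methylbut-1-yn-1-yl)-2,6-dimethoxybenzaldehyde | COc1cc(Br)c(C#CC(C)(C)O)c(OC)c1C=O | intermediate
5 | 4-bromo-3-[(1Z)-3-hydroxy-3-methylbut-1-en-1-yl]-2,6-dimethoxybenzaldehyde | COc1cc(Br)c(/C=C\C(C)(C)O)c(OC)c1C=O | intermediate
6 | 5,7-dimethoxy-2,2-dimethyl-2H-chromene-6-carbaldehyde | COc1cc2OC(C)(C)C=Cc2c(OC)c1C=O | intermediate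
7 | acetophenone | CC(=O)c1ccccc1 | starting material
8 | lithium enolate of acetophenone (lithium 1-phenylethenolate) | [Li]OC(=C)c1ccccc1 | intermediate
9 | lithium aldolate (lithium alkoxide of 10, racemic) | COc1cc2OC(C)(C)C=Cc2c(OC)c1C(O[Li])CC(=O)c1ccccc1 | intermediate
10 | 3-(5,7-dimethoxy-2,2-dimethyl-2H-chromen-6-yl)-3-hydroxy-1-phenylpropan-1-one (racemic) | COc1cc2OC(C)(C)C=Cc2c(OC)c1C(O)CC(=O)c1ccccc1 | intermediate
11 | 1-(5,7-dimethoxy-2,2-dimethyl-2H-chromen-6-yl)-3-phenylpropane-1,3-dione | COc1cc2OC(C)(C)C=Cc2c(OC)c1C(=O)CC(=O)c1ccccc1 | intermediate
12 | aryloxydichloroborane chelate (5-O-dichloroboryl derivative of the diketone) | COc1cc2OC(C)(C)C=Cc2c(OB(Cl)Cl)c1C(=O)CC(=O)c1ccccc1 | intermediate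
13 | 1-(5-hydroxy-7-methoxy-2,2-dimethyl-2H-chromen-6-yl)-3-phenylpropane-1,3-dione | COc1cc2c(c(O)c1C(=O)CC(=O)c1ccccc1)C=CC(C)(C)O2 | target

Total step count: 7
Longest linear sequence: 7 steps (1 → 2 → 4 → 5 → 6 → 10 → 11 → 13)

Steps most likely to fail

1. Step 4. The hindered tertiary alkoxide may couple slowly, so that reductive loss of bromine, loss of water from the allylic alcohol to a diene, or Z-to-E isomerisation that moves the oxygen out of reach could take over. The fallback builds the pyran ring from a phenol and an enal instead of from an aryl halide and an alcohol. It sets out from 1. Miyaura borylation (B2pin2, Pd(dppf)Cl2, KOAc, dioxane, 80 °C) would give 2,6-dimethoxy-4-(4,4,5,5-tetramethyl-1,3,2-dioxaborolan-2-yl)benzaldehyde F1. Oxidation of the C–B bond with trimethylamine N-oxide (THF, rt), which spares the aldehyde, would give 4-hydroxy-2,6-dimethoxybenzaldehyde F2. Condensation of F2 with 3-methylbut-2-enal (ethylenediammonium diacetate cat., xylene, 140 °C) should then form the chromene by ortho C-alkylation, loss of water to an ortho-quinone methide and oxa-6π electrocyclisation. The two positions ortho to the phenol are equivalent, so one chromene is expected, and the sequence returns to the route at 6.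

2. Step 7. Ether cleavage may stop short or reach the C7 methoxy group, boron may be held back by the diketone, and the acid released may drive cyclodehydration of the 2-hydroxyaryl diketone to a flavone or add to the electron-rich chromene alkene. The fallback moves the cleavage to the aldehyde stage, where only a simple formyl chelate is involved and the site of cleavage can be assigned before material is committed, and carries the phenol as an acetal. It sets out from 6. BCl3 (CH2Cl2, −78 → 0 °C) should give 5-hydroxy-7-methoxy-2,2-dimethyl-2H-chromene-6-carbaldehyde F3. MOMCl and iPr2NEt (CH2Cl2, 0 °C → rt) would give 7-methoxy-5-(methoxymethoxy)-2,2-dimethyl-2H-chromene-6-carbaldehyde F4. Aldol addition of enolate 8 under the conditions of step 5 would give racemic 3-hydroxy-3-[7-methoxy-5-(methoxymethoxy)-2,2-dimethyl-2H-chromen-6-yl]-1-phenylpropan-1-one F5. IBX oxidation as in step 6 would give 1-[7-methoxy-5-(methoxymethoxy)-2,2-dimethyl-2H-chromen-6-yl]-3-phenylpropane-1,3-dione F6. Brief treatment with catalytic HCl in MeOH at 40 °C would remove the acetal and return to the route at 13.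

3. Step 5. Addition to the doubly ortho-substituted, electron-rich aldehyde is reversible, so retro-aldol cleavage on warming or dehydration of the electron-rich benzylic carbinol to the chalcone may erode the product. The fallback forms the carbon–carbon bond irreversibly at the ketone oxidation level. It sets out from 6. MeMgBr (THF, 0 °C) would give racemic 1-(5,7-dimethoxy-2,2-dimethyl-2H-chromen-6-yl)ethanol F7. Oxidation with IBX (EtOAc, 75 °C) would give 1-(5,7-dimethoxy-2,2-dimethyl-2H-chromen-6-yl)ethanone F8. Claisen condensation of its sodium enolate with methyl benzoate (NaH, THF, reflux, then dilute acid) should deliver the diketone, driven by deprotonation of the product, and returns to the route at 11.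

Further compounds
F1 | step 4 | 2,6-dimethoxy-4-(4,4,5,5-tetramethyl-1,3,2-dioxaborolan-2-yl)benzaldehyde | COc1cc(B2OC(C)(C)C(C)(C)O2)cc(OC)c1C=O
F2 | step 4 | 4-hydroxy-2,6-dimethoxybenzaldehyde | COc1cc(O)cc(OC)c1C=O
F3 | step 7 | 5-hydroxy-7-methoxy-2,2-dimethyl-2H-chromene-6-carbaldehyde | COc1cc2OC(C)(C)C=Cc2c(O)c1C=O
F4 | step 7 | 7-methoxy-5-(methoxymethoxy)-2,2-dimethyl-2H-chromene-6-carbaldehyde | COCOc1c(C=O)c(OC)cc2OC(C)(C)C=Cc12
F5 | step 7 | 3-hydroxy-3-[7-methoxy-5-(methoxymethoxy)-2,2-dimethyl-2H-chromen-6-yl]-1-phenylpropan-1-one (racemic) | COCOc1c(C(O)CC(=O)c3ccccc3)c(OC)cc2OC(C)(C)C=Cc12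
F6 | step 7 | 1-[7-methoxy-5-(methoxymethoxy)-2,2-dimethyl-2H-chromen-6-yl]-3-phenylpropane-1,3-dione | COCOc1c(C(=O)CC(=O)c3ccccc3)c(OC)cc2OC(C)(C)C=Cc12
F7 | step 5 | 1-(5,7-dimethoxy-2,2-dimethyl-2H-chromen-6-yl)ethanol (racemic) | COc1cc2OC(C)(C)C=Cc2c(OC)c1C(C)O
F8 | step 5 | 1-(5,7-dimethoxy-2,2-dimethyl-2H-chromen-6-yl)ethanone | COc1cc2OC(C)(C)C=Cc2c(OC)c1C(C)=O
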